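## Retrosynthetic overview

1. Target 26 ⇐ hydrogenation of isopropenyl cage 25 ⇐ oxidative radical cascade of bicyclic 1,3‑diketone 24 (C3 radical, 7‑exo onto the endo C7 prenyl, then 5‑exo onto the C3 prenyl): seven‑membered cage ring, then cyclopentane, formed last.
2. 24 ⇐ adamantane alcohol 18 (stores the C7 aldehyde in the endo position) by retro‑aldol/vinyl addition, formate reduction and cross‑metathesis.
3. 18 ⇐ demethylation/intramolecular aldol of 16; 16 ⇐ asymmetric C‑alkylation of arene 14 with bromo enal 4, then intramolecular Michael addition closing ring B (C1–C8 bond) on the phloroglucinol‑derived ring A.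
4. Fragments: 14 from 5‑methoxyresorcinol, isobutyronitrile, geranyl bromide and prenyl bromide; 4 from diethyl isopropylidenemalonate.
5. Ring order: ring A (aromatic) → ring B (Michael) → temporary adamantane ring (aldol, reopened) → seven‑membered ring → cyclopentane (radical cascade).

The pseudo‑enantiomer of the cinchona catalyst in step 9 is chosen to deliver the enantiomer drawn. Names use the usual numbering of this compound class (C1 acyl bridgehead, C2–C4 dione bridge, C5 geranyl bridgehead, C8 CMe2, C9 bridging ketone; endo = on the side of the C2–C4 bridge; prenyl = 3‑methylbut‑2‑enyl; geranyl = (2E)‑3,7‑dimethylocta‑2,6‑dienyl), and 1,3‑diketones are drawn as one enol tautomer.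

## Route

Step 1
Reactants: 1 diethyl 2‑(propan‑2‑ylidene)propanedioate
Product: 2 2‑(propan‑2‑ylidene)propane‑1,3‑diol
Conditions: i‑Bu2AlH (4.4 equiv), CH2Cl2, −78 to 0 °C; Rochelle salt work‑up
Reagents that add atoms: none
Why: Ester reduction; the electrophilic aluminium hydride reduces both conjugated esters 1,2 and leaves the tetrasubstituted alkene (no stereocentre).

Step 2
Reactants: 2 2‑(propan‑2‑ylidene)propane‑1,3‑diol
Product: 3 2‑(hydroxymethyl)‑3‑methylbut‑2‑enal
Conditions: MnO2 (activated, 8 equiv), CH2Cl2, 20 °C, stopped at mono‑oxidation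
Reagents that add atoms: none
Why: Allylic alcohol oxidation; after the first oxidation the remaining CH2OH sits on an electron‑poor enal and reacts much more slowly, so the hydroxy enal can be isolated.

Step 3
Reactants: 3 2‑(hydroxymethyl)‑3‑methylbut‑2‑enal
Product: 4 2‑(bromomethyl)‑3‑methylbut‑2‑enal
Conditions: PBr3 (0.4 equiv), Et2O, −20 °C
Reagents that add atoms: phosphorus tribromide, BrP(Br)Br
Why: Alcohol‑to‑bromide substitution (SN2 at the primary allylic carbon) at low temperature leaves the enal untouched.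

Step 4
Reactants: 5 geraniol
Product: 6 geranyl bromide
Conditions: PBr3 (0.4 equiv), Et2O, −10 °C
Reagents that add atoms: phosphorus tribromide, BrP(Br)Br
Why: Alcohol‑to‑bromide substitution (SN2) without allylic transposition keeps the E double bond.

Step 5
Reactants: 7 prenol (3‑methylbut‑2‑en‑1‑ol)
Product: 8 prenyl bromide
Conditions: PBr3 (0.4 equiv), Et2O, −10 °C
Reagents that add atoms: phosphorus tribromide, BrP(Br)Br
Why: Alcohol‑to‑bromide substitution (SN2) on the primary allylic alcohol.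

Step 6
Reactants: 9 5‑methoxyresorcinol; 10 isobutyronitrile
Product: 12 1‑(2,4‑dihydroxy‑6‑methoxyphenyl)‑2‑methylpropan‑1‑one, via ketiminium chloride 11 (not isolated)
Conditions: ZnCl2, HCl (g), Et2O, 0 °C; then H2O, 100 °C
Reagents that add atoms: water, O; hydrogen chloride, Cl
Why: Houben–Hoesch acylation; the nitrilium ion attacks a ring position ortho to one hydroxyl and para to the other, preferring the two equivalent, less hindered sites next to OMe over the site between the hydroxyls, and hydrolysis of the ketiminium salt gives the ketone (the minor symmetric isomer is removed by crystallisation).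

Step 7
Reactants: 12 1‑(2,4‑dihydroxy‑6‑methoxyphenyl)‑2‑methylpropan‑1‑one; 6 geranyl bromide
Product: 13 1‑(3‑geranyl‑2,4‑dihydroxy‑6‑methoxyphenyl)‑2‑methylpropan‑1‑one
Conditions: KOH (10 % aq.), 0 to 20 °C
Reagents that add atoms: none
Why: Phenoxide C‑alkylation (SN2); the carbon between the two oxido groups is the most nucleophilic and the protic medium suppresses O‑alkylation, and the E alkene is not touched (the 5‑isomer is separated).

Step 8
Reactants: 13 1‑(3‑geranyl‑2,4‑dihydroxy‑6‑methoxyphenyl)‑2‑methylpropan‑1‑one; 8 prenyl bromide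
Product: 14 1‑(3‑geranyl‑2,4‑dihydroxy‑6‑methoxy‑5‑prenylphenyl)‑2‑methylpropan‑1‑one
Conditions: KOH (10 % aq.), 0 to 20 °C
Reagents that add atoms: none
Why: Second phenoxide C‑alkylation (SN2) goes to the only remaining ring CH, because attack there is less hindered than at the geranyl‑bearing carbon and restores aromaticity.

Step 9
Reactants: 14 1‑(3‑geranyl‑2,4‑dihydroxy‑6‑methoxy‑5‑prenylphenyl)‑2‑methylpropan‑1‑one; 4 2‑(bromomethyl)‑3‑methylbut‑2‑enal
Product: 16 5‑geranyl‑1‑isobutyryl‑2‑methoxy‑8,8‑dimethyl‑4,9‑dioxo‑3‑prenylbicyclo[3.3.1]non‑2‑ene‑7‑carbaldehyde (C7 epimers), via dearomatised enal 15 (not isolated)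
Conditions: O‑allyl‑N‑(9‑anthracenylmethyl)cinchonidinium or ‑cinchoninium bromide (10 mol %; one pseudo‑enantiomer, selected for the required C5 configuration), CsOH·H2O (2.5 equiv), toluene–CH2Cl2, −50 to −20 °C
Reagents that add atoms: none
Why: Asymmetric phase‑transfer C‑alkylation followed by intramolecular Michael addition; with no ring CH left the dianion is alkylated at the geranyl‑bearing carbon between the two oxido groups on the face left open by the chiral ammonium ion (sets C5), and the acyl‑bearing enolate carbon then adds 6‑exo to the β,β‑dimethyl enal on the only face the tether can reach (sets C1 and the C1–C8 bond), C7 remaining an epimer mixture.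

Step 10
Reactants: 16 5‑geranyl‑1‑isobutyryl‑2‑methoxy‑8,8‑dimethyl‑4,9‑dioxo‑3‑prenylbicyclo[3.3.1]non‑2‑ene‑7‑carbaldehyde
Product: 18 5‑geranyl‑10‑hydroxy‑1‑isobutyryl‑8,8‑dimethyl‑3‑prenyladamantane‑2,4,9‑trione, via enol aldehyde 17 (not isolated)
Conditions: LiCl, DMSO, 120 °C; aq. NH4Cl work‑up
Reagents that add atoms: none
Why: Nucleophilic demethylation of the vinylogous ester (SN2 by chloride) then intramolecular aldol addition; only the endo aldehyde can reach C3, and enolisation of the aldehyde feeds both C7 epimers into the adamantane, which fixes C3 and the endo bond at C7 (the carbinol centre is not needed later).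

Step 11
Reactants: 18 5‑geranyl‑10‑hydroxy‑1‑isobutyryl‑8,8‑dimethyl‑3‑prenyladamantane‑2,4,9‑trione
Product: 21 1‑(4‑acetoxy‑5‑geranyl‑1‑isobutyryl‑8,8‑dimethyl‑2,9‑dioxo‑3‑prenylbicyclo[3.3.1]non‑3‑en‑7‑endo‑yl)prop‑2‑enyl acetate, via endo aldehyde 19 (not isolated), via allylic alcohol 20 (not isolated)
Conditions: CH2=CHMgBr, CeCl3, THF, −78 °C; then Ac2O, DMAP, −78 to 0 °C
Reagents that add atoms: vinylmagnesium bromide, C=C[Mg]Br; acetic anhydride, CC(=O)OC(C)=O
Why: Retro‑aldol, organocerium 1,2‑addition and acylation; the alkoxide opens to the endo aldehyde, which the weakly basic vinyl cerium reagent captures at −78 °C before it can epimerise, so C7 keeps its configuration (the carbinol centre is uncontrolled and is removed in step 12; the enolate is acetylated on its less hindered oxygen).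

Step 12
Reactants: 21 1‑(4‑acetoxy‑5‑geranyl‑1‑isobutyryl‑8,8‑dimethyl‑2,9‑dioxo‑3‑prenylbicyclo[3.3.1]non‑3‑en‑7‑endo‑yl)prop‑2‑enyl acetate
Product: 22 7‑endo‑allyl‑5‑geranyl‑1‑isobutyryl‑8,8‑dimethyl‑2,9‑dioxo‑3‑prenylbicyclo[3.3.1]non‑3‑en‑4‑yl acetate
Conditions: Pd2(dba)3·CHCl3 (2.5 mol %), PBu3, HCO2H, Et3N, THF, 50 °C
Reagents that add atoms: none
Why: Tsuji formate reduction; hydride is delivered from palladium to the more substituted terminus of the π‑allyl to give the terminal alkene, while the enol acetate keeps C3 from attacking the π‑allyl and C7 is not touched.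

Step 13
Reactants: 22 7‑endo‑allyl‑5‑geranyl‑1‑isobutyryl‑8,8‑dimethyl‑2,9‑dioxo‑3‑prenylbicyclo[3.3.1]non‑3‑en‑4‑yl acetate
Product: 24 5‑geranyl‑4‑hydroxy‑1‑isobutyryl‑8,8‑dimethyl‑3,7‑endo‑diprenylbicyclo[3.3.1]non‑3‑ene‑2,9‑dione, via prenyl enol acetate 23 (not isolated)
Conditions: second‑generation Grubbs catalyst (5 mol %), 2‑methylbut‑2‑ene (excess), CH2Cl2, 40 °C; then K2CO3 (cat.), MeOH, 0 °C
Reagents that add atoms: 2‑methylbut‑2‑ene, CC=C(C)C
Why: Olefin cross‑metathesis of the monosubstituted alkene with 2‑methylbut‑2‑ene (the trisubstituted prenyl and geranyl alkenes do not react), then methanolysis of the activated enol ester.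

Step 14
Reactants: 24 5‑geranyl‑4‑hydroxy‑1‑isobutyryl‑8,8‑dimethyl‑3,7‑endo‑diprenylbicyclo[3.3.1]non‑3‑ene‑2,9‑dione
Product: 25 isopropenyl analogue of the target (C(CH3)=CH2 in place of the ring isopropyl group)
Conditions: Mn(OAc)3·2H2O (2.2 equiv), Cu(OAc)2·H2O (1 equiv), degassed AcOH, 25 °C
Reagents that add atoms: none
Why: Oxidative free‑radical cyclisation cascade; the C3 radical adds 7‑exo to the endo C7 prenyl alkene (the cage fixes C3), the tertiary radical closes 5‑exo onto the C3 prenyl group with the new side chain on the convex face, and Cu(OAc)2 turns the last radical into the isopropenyl group; 25 is the isomer whose ring‑fusion CH carries the CMe2 arm on the C2 side, and its epimer (arm on the C4 side) is removed by chromatography.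

Step 15
Reactants: 25 isopropenyl analogue of the target
Product: 26 CNP0379246.1 (target)
Conditions: H2 (1 atm), RhCl(PPh3)3 (10 mol %), benzene–EtOH, 25 °C
Reagents that add atoms: none
Why: Homogeneous hydrogenation; RhCl(PPh3)3 reduces the 1,1‑disubstituted alkene and leaves the two trisubstituted geranyl alkenes, and the new CH carries two methyl groups so no stereocentre is created.

## Compound list

1 | diethyl 2‑(propan‑2‑ylidene)propanedioate | CCOC(=O)C(=C(C)C)C(=O)OCC | starting material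
2 | 2‑(propan‑2‑ylidene)propane‑1,3‑diol | CC(C)=C(CO)CO | intermediate
3 | 2‑(hydroxymethyl)‑3‑methylbut‑2‑enal | CC(C)=C(CO)C=O | intermediate
4 | 2‑(bromomethyl)‑3‑methylbut‑2‑enal | CC(C)=C(CBr)C=O | intermediate
5 | geraniol | CC(C)=CCC/C(C)=C/CO | starting material
6 | geranyl bromide | CC(C)=CCC/C(C)=C/CBr | intermediate
7 | prenol (3‑methylbut‑2‑en‑1‑ol) | CC(C)=CCO | starting material
8 | prenyl bromide | CC(C)=CCBr | intermediate
9 | 5‑methoxyresorcinol | COc1cc(O)cc(O)c1 | starting material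
10 | isobutyronitrile | CC(C)C#N | starting material
11 | ketiminium chloride of 12 (not isolated) | CC(C)C(=[NH2+])c1c(O)cc(O)cc1OC.[Cl-] | intermediate
12 | 1‑(2,4‑dihydroxy‑6‑methoxyphenyl)‑2‑methylpropan‑1‑one | CC(C)C(=O)c1c(O)cc(O)cc1OC | intermediate
13 | 1‑(3‑geranyl‑2,4‑dihydroxy‑6‑methoxyphenyl)‑2‑methylpropan‑1‑one | CC(C)C(=O)c1c(O)c(C/C=C(\C)CCC=C(C)C)c(O)cc1OC | intermediate
14 | 1‑(3‑geranyl‑2,4‑dihydroxy‑6‑methoxy‑5‑prenylphenyl)‑2‑methylpropan‑1‑one | CC(C)C(=O)c1c(O)c(C/C=C(\C)CCC=C(C)C)c(O)c(CC=C(C)C)c1OC | intermediate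
15 | dearomatised enal: 6‑geranyl‑6‑(2‑formyl‑3‑methylbut‑2‑enyl)‑5‑hydroxy‑4‑isobutyryl‑3‑methoxy‑2‑prenylcyclohexa‑2,4‑dien‑1‑one, C6 as in SMILES (not isolated) | CC(C)=CCC/C(C)=C/C[C@@]1(CC(C=O)=C(C)C)C(=O)C(CC=C(C)C)=C(OC)C(C(=O)C(C)C)=C1O | intermediate
16 | 5‑geranyl‑1‑isobutyryl‑2‑methoxy‑8,8‑dimethyl‑4,9‑dioxo‑3‑prenylbicyclo[3.3.1]non‑2‑ene‑7‑carbaldehyde, C1 and C5 as in SMILES, C7 epimer mixture | CC(C)=CCC/C(C)=C/C[C@]12CC(C=O)C(C)(C)[C@](C(=O)C(C)C)(C1=O)C(OC)=C(CC=C(C)C)C2=O | intermediate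
17 | enol aldehyde: 16 with OH in place of OMe, C7 epimer mixture (not isolated) | CC(C)=CCC/C(C)=C/C[C@]12CC(C=O)C(C)(C)[C@](C(=O)C(C)C)(C1=O)C(O)=C(CC=C(C)C)C2=O | intermediate
18 | 5‑geranyl‑10‑hydroxy‑1‑isobutyryl‑8,8‑dimethyl‑3‑prenyladamantane‑2,4,9‑trione (C10 = former formyl carbon, bonded to C3 and C7; carbinol configuration not defined) | CC(C)=CCC/C(C)=C/C[C@]12C[C@@H]3C(C)(C)[C@](C(=O)C(C)C)(C1=O)C(=O)[C@](CC=C(C)C)(C2=O)C3O | intermediate
19 | endo aldehyde: 7‑endo‑formyl‑5‑geranyl‑4‑hydroxy‑1‑isobutyryl‑8,8‑dimethyl‑3‑prenylbicyclo[3.3.1]non‑3‑ene‑2,9‑dione (not isolated, present as enolate) | CC(C)=CCC/C(C)=C/C[C@]12C[C@@H](C=O)C(C)(C)[C@](C(=O)C(C)C)(C1=O)C(=O)C(CC=C(C)C)=C2O | intermediate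
20 | allylic alcohol: 7‑endo‑(1‑hydroxyprop‑2‑enyl) analogue of 19, carbinol configuration not defined (not isolated, present as alkoxide) | CC(C)=CCC/C(C)=C/C[C@]12C[C@@H](C(O)C=C)C(C)(C)[C@](C(=O)C(C)C)(C1=O)C(=O)C(CC=C(C)C)=C2O | intermediate
21 | 1‑(4‑acetoxy‑5‑geranyl‑1‑isobutyryl‑8,8‑dimethyl‑2,9‑dioxo‑3‑prenylbicyclo[3.3.1]non‑3‑en‑7‑endo‑yl)prop‑2‑enyl acetate | CC(C)=CCC/C(C)=C/C[C@]12C[C@@H](C(OC(C)=O)C=C)C(C)(C)[C@](C(=O)C(C)C)(C1=O)C(=O)C(CC=C(C)C)=C2OC(C)=O | intermediate
22 | 7‑endo‑allyl‑5‑geranyl‑1‑isobutyryl‑8,8‑dimethyl‑2,9‑dioxo‑3‑prenylbicyclo[3.3.1]non‑3‑en‑4‑yl acetate | CC(C)=CCC/C(C)=C/C[C@]12C[C@@H](CC=C)C(C)(C)[C@](C(=O)C(C)C)(C1=O)C(=O)C(CC=C(C)C)=C2OC(C)=O | intermediate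
23 | prenyl enol acetate: 7‑endo‑prenyl analogue of 22 (not isolated) | CC(C)=CCC/C(C)=C/C[C@]12C[C@@H](CC=C(C)C)C(C)(C)[C@](C(=O)C(C)C)(C1=O)C(=O)C(CC=C(C)C)=C2OC(C)=O | intermediate
24 | 5‑geranyl‑4‑hydroxy‑1‑isobutyryl‑8,8‑dimethyl‑3,7‑endo‑diprenylbicyclo[3.3.1]non‑3‑ene‑2,9‑dione | CC(C)=CCC/C(C)=C/C[C@]12C[C@@H](CC=C(C)C)C(C)(C)[C@](C(=O)C(C)C)(C1=O)C(=O)C(CC=C(C)C)=C2O | intermediate
25 | isopropenyl analogue of the target (all ring stereocentres as in the target) | CC(C)=CCC/C(C)=C/C[C@@]12C[C@H]3C[C@@H]4C(C)(C)[C@@H](C(C)=C)C[C@]4(C1=O)C(=O)[C@@](C(=O)C(C)C)(C2=O)C3(C)C | intermediate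
26 | CNP0379246.1 | CC(C)=CCC/C(C)=C/C[C@@]12C[C@H]3C[C@@H]4C(C)(C)[C@@H](C(C)C)C[C@]4(C1=O)C(=O)[C@@](C(=O)C(C)C)(C2=O)C3(C)C | target

## Step count and weak points

Total step count: 15. Longest linear sequence: 10 steps (steps 6–15 from 5‑methoxyresorcinol; equally steps 1–3 then 9–15, or step 4 then 7–15).

Steps most likely to fail:

1. Step 14 (radical cascade). The configuration at the ring‑fusion CH is not secured: a simple steric model suggests the unwanted epimer (CMe2 arm toward C4) may even be favoured, so the yield of 25 may be well below half. Cu(OAc)2 can also oxidise the first tertiary radical before the second ring closes. Fallback: starting from 24, brominate the enol carbon with NBS in CH2Cl2 at −78 °C to give the 3‑bromo‑3‑prenyl‑2,4‑dione F1. Treat it with Bu3SnH (slow addition) and Et3B/air in toluene at 0 to 20 °C. The same C3 radical is formed by bromine abstraction, the two ring closures run as a reductive chain, and the last radical takes hydrogen from the stannane, so the isopropyl group is formed directly. This comes back to the route at 26 and leaves out 25 and the hydrogenation; the two ring‑fusion epimers are separated as before.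

2. Step 9 (asymmetric alkylation/Michael). The choice between the geranyl‑bearing and the prenyl‑bearing ring carbon, O‑alkylation, the choice of enolate carbon in the Michael step and the level of face selection are all untested on this substrate. Fallback: starting from 14 (and from 3, which is acetylated with Ac2O/pyridine to the acetate F2), use an allylic alkylation with zerovalent palladium: Pd2(dba)3, (R,R)‑DACH‑phenyl Trost ligand, Cs2CO3, THF, 0 °C. Ionisation of the acetate gives the 2‑formyl‑1,1‑dimethylallyl complex, which is attacked at its CH2 end. Because C‑allylation of this enolate is reversible, the more stable dienone 15 accumulates. DBU then brings about the Michael ring closure, and the route is rejoined at 16.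

3. Step 11 (retro‑aldol/vinyl addition/acetylation). The released aldehyde may epimerise before capture, the organometallic may add to a ketone, and the double acetylation may be incomplete. Fallback: starting from 18, treat with methoxymethylenetriphenylphosphorane (from Ph3PCH2OMe chloride and KOtBu, THF, −78 to 0 °C); retro‑aldol and Wittig reaction give the enol ether F3. Hydrolysis with oxalic acid in THF–water gives the homologated endo aldehyde F4, and a second Wittig reaction with isopropylidenetriphenylphosphorane (from isopropyltriphenylphosphonium iodide and n‑BuLi) gives the prenyl group. This comes back to the route at 24 and leaves out 21 and 22.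

Further compounds

F1 | step 14 | 3‑bromo‑5‑geranyl‑1‑isobutyryl‑8,8‑dimethyl‑3,7‑endo‑diprenylbicyclo[3.3.1]nonane‑2,4,9‑trione (C3 configuration not defined) | CC(C)=CCC/C(C)=C/C[C@]12C[C@@H](CC=C(C)C)C(C)(C)[C@](C(=O)C(C)C)(C1=O)C(=O)C(Br)(CC=C(C)C)C2=O
F2 | step 9 | (2‑formyl‑3‑methylbut‑2‑enyl) acetate | CC(C)=C(C=O)COC(C)=O
F3 | step 11 | 5‑geranyl‑4‑hydroxy‑1‑isobutyryl‑7‑endo‑(2‑methoxyethenyl)‑8,8‑dimethyl‑3‑prenylbicyclo[3.3.1]non‑3‑ene‑2,9‑dione (E/Z mixture) | CC(C)=CCC/C(C)=C/C[C@]12C[C@@H](C=COC)C(C)(C)[C@](C(=O)C(C)C)(C1=O)C(=O)C(CC=C(C)C)=C2O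
F4 | step 11 | 2‑(5‑geranyl‑4‑hydroxy‑1‑isobutyryl‑8,8‑dimethyl‑2,9‑dioxo‑3‑prenylbicyclo[3.3.1]non‑3‑en‑7‑endo‑yl)acetaldehyde | CC(C)=CCC/C(C)=C/C[C@]12C[C@@H](CC=O)C(C)(C)[C@](C(=O)C(C)C)(C1=O)C(=O)C(CC=C(C)C)=C2O
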